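Numbering (daucane): ring A = cyclopentane C1(quaternary, Me)–C2–C3–C4(OH, iPr)–C5(H). Ring B = cycloheptene C1–C5–C6(OAr)–C7=C8(Me)–C9(OH)–C10. β = the face of the C1 methyl group.
Cuts: first the C6–O acyl bond, the C9–O silyl group and the C6–H bond (back to the ketone). Then C1–C2 and C4–C5 together, which splits ring A into 1-isopropylcyclopropanol and a ring-B cyclohepta-2,6-dienone. Then C7=C8 (metathesis), C6–C7 (vinyl Grignard), C5=C1 (metathesis inside a temporary δ-lactone) and C9–C10 (methallylation).
Enabling feature: C4–OH is β to the C6 oxygen through C5 (aldol retron), and quaternary C1 is the β-carbon of the ring-B enone C6(=O)–C5=C1 (Michael retron). C2–C3–C4 is therefore a ketone homoenolate, stored as a cyclopropanol whose three-membered ring is enlarged by C1 and C5 to ring A.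
Forward order: C9 carbinol, temporary lactone (locks C5=C1 as Z), ring B, ring A, then C6 reduction, acylation and desilylation.
Stereochemistry: C9 from a catalytic asymmetric methallylation. C1 from C9 (1,3-anti addition). C4 and C5 from the zinc-chelated, reversible aldol (trans-fused aldolate as thermodynamic sink). C6 from hydride delivery by the C4 hydroxyl.

Key step: step 9

Step 1
Reactants: 1 methacrolein; 2 tributyl(2-methylallyl)stannane
Product: 3 (R)-2,5-dimethylhexa-1,5-dien-3-ol
Conditions: Ti(OiPr)4 (10 mol %), (R)-BINOL (20 mol %), 4 Å MS, CH2Cl2, −20 °C; aq NaHCO3 work-up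
Reagents that add atoms: none
Why: Keck asymmetric allylation, in which the (R)-BINOL–titanium Lewis acid activates the aldehyde and exposes its Re face to the methallylstannane in an open transition state, so that C9 is set as R and the enal reacts 1,2 as usual.

Step 2
Reactants: 3 (R)-2,5-dimethylhexa-1,5-dien-3-ol; 4 acryloyl chloride
Product: 5 (R)-2,5-dimethylhexa-1,5-dien-3-yl acrylate
Conditions: Et3N, DMAP (cat.), CH2Cl2, 0 °C
Reagents that add atoms: none
Why: DMAP-catalysed O-acylation of a secondary allylic alcohol with an acid chloride, which does not touch C9.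

Step 3
Reactants: 5 (R)-2,5-dimethylhexa-1,5-dien-3-yl acrylate
Product: 6 (R)-4-methyl-6-(prop-1-en-2-yl)-5,6-dihydro-2H-pyran-2-one
Conditions: second-generation Grubbs catalyst RuCl2(=CHPh)(PCy3)(H2IMes) (5 mol %), CH2Cl2 (5 mM), reflux
Reagents that add atoms: none
Why: Ring-closing metathesis of an acrylate with a 1,1-disubstituted alkene, a standard entry to 4-methyl-5,6-dihydropyran-2-ones, in which six-ring closure on the unhindered methallyl alkene should outrun five-ring closure on the isopropenyl group at the ester-bearing carbon, and the ring forces C5=C1 to be Z.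

Step 4
Reactants: 6 (R)-4-methyl-6-(prop-1-en-2-yl)-5,6-dihydro-2H-pyran-2-one
Product: 7 (R,Z)-5-hydroxy-N-methoxy-N,3,6-trimethylhepta-2,6-dienamide
Conditions: MeONHMe·HCl, AlMe3, CH2Cl2, 0 to 23 °C; aq Rochelle salt
Reagents that add atoms: N,O-dimethylhydroxylamine hydrochloride, CNOC.Cl
Why: Weinreb aminolysis of a lactone with the weakly basic aluminium amide cleaves only the acyl–oxygen bond, so the Z alkene and C9 are kept.

Step 5
Reactants: 7 (R,Z)-5-hydroxy-N-methoxy-N,3,6-trimethylhepta-2,6-dienamide
Product: 8 (R,Z)-5-[(tert-butyldimethylsilyl)oxy]-N-methoxy-N,3,6-trimethylhepta-2,6-dienamide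
Conditions: TBSOTf, 2,6-lutidine, CH2Cl2, −78 to 0 °C
Reagents that add atoms: tert-butyldimethylsilyl triflate, CC(C)(C)[Si](C)(C)OS(=O)(=O)C(F)(F)F
Why: Fast silylation of the secondary alcohol blocks relactonisation and installs the bulky group that later steers the key step.

Step 6
Reactants: 8 (R,Z)-5-[(tert-butyldimethylsilyl)oxy]-N-methoxy-N,3,6-trimethylhepta-2,6-dienamide; 9 vinylmagnesium bromide
Product: 10 (R,Z)-7-[(tert-butyldimethylsilyl)oxy]-5,8-dimethylnona-1,4,8-trien-3-one
Conditions: THF, −78 to 0 °C; poured into cold 1 M HCl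
Reagents that add atoms: none
Why: Weinreb ketone synthesis, in which the magnesium-chelated tetrahedral adduct survives until the acidic quench, so addition stops at the ketone and the freed amine is protonated before it can add to the vinyl ketone.

Step 7
Reactants: 10 (R,Z)-7-[(tert-butyldimethylsilyl)oxy]-5,8-dimethylnona-1,4,8-trien-3-one
Product: 11 (R)-4-[(tert-butyldimethylsilyl)oxy]-3,6-dimethylcyclohepta-2,6-dien-1-one
Conditions: second-generation Hoveyda–Grubbs catalyst RuCl2(=CH-2-iPrOC6H4)(H2IMes) (10 mol %), toluene (2 mM), 80 °C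
Reagents that add atoms: none
Why: Ring-closing metathesis of a vinyl ketone with a 1,1-disubstituted alkene, a known route to 3-methylcycloalk-2-enones, helped here by the Z C5=C1 alkene, which holds the two termini close so that closure of ring B beats dimerisation.

Step 8
Reactants: 12 methyl isobutyrate; 13 ethylmagnesium bromide
Product: 14 1-isopropylcyclopropan-1-ol
Conditions: Ti(OiPr)4 (20 mol %), EtMgBr (2.4 equiv), Et2O, 20 °C; aq work-up
Reagents that add atoms: none
Why: Kulinkovich reaction, in which the titanacyclopropane formed from two ethyl groups acts as a 1,2-dicarbanion towards the ester and closes the cyclopropanol.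

Step 9
Reactants: 11 (R)-4-[(tert-butyldimethylsilyl)oxy]-3,6-dimethylcyclohepta-2,6-dien-1-one; 14 1-isopropylcyclopropan-1-ol
Product: 17 (3R,3aR,7R,8aR)-7-[(tert-butyldimethylsilyl)oxy]-3-hydroxy-3-isopropyl-6,8a-dimethyl-2,3,3a,7,8,8a-hexahydroazulen-4(1H)-one, via zinc homoenolate 15 (not isolated), via zinc dienolate 16 (not isolated)
Conditions: 14 (2.2 equiv), Et2Zn (1.1 equiv), THF/DMPU, 0 to 23 °C; then CuCl(IMes) (10 mol %, IMes = 1,3-dimesitylimidazol-2-ylidene), 11, −20 to 23 °C, held at 23 °C until the aldolates have equilibrated; pH 7 buffer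
Reagents that add atoms: none
Why: Proposed new method: Et2Zn converts 14 into the zinc bis(cyclopropoxide), strain-driven cleavage of a C–C bond next to oxygen gives the carbonyl-chelated β-zincio ketone 15, transmetalation to the NHC-bound monovalent copper centre and 1,4-addition to the C6(=O)–C5=C1 enone of 11 forms C1–C2, and the zinc dienolate 16 then attacks its own isopropyl ketone to form C4–C5, so that the three-membered ring is enlarged by C1 and C5 to ring A (formal [3+2] annulation). The closest known reaction types are the conjugate addition/aldol annulation of cyclopropanol-derived zinc homoenolates with acyclic aryl enones, the copper-promoted [3+2] annulation of ester zinc homoenolates with alkynoates, and the NHC–copper-catalysed addition of dialkylzincs to 3-methylcycloalkenones, which shows that such a quaternary carbon can be made; new here are the β,β-disubstituted cyclic dienone as acceptor and the stop at the tertiary aldol. Ring A closes by a 5-(enolexo)-exo-trig aldol addition. C1 is controlled by C9, whose silyloxy group stands pseudoaxial on the β face to avoid A(1,2) strain with the C8 methyl group and screens that face in a 1,3-relation, so that C2 enters from the α face and the methyl group ends up β (1R in daucane numbering), while C4 is controlled by zinc bridging the enolate and ketone oxygens, which sets the C4–O bond syn to C6 and turns the isopropyl group away from ring B (4R). C5 is under thermodynamic control, since closure on the ring-B enolate is kinetically easiest to the cis-fused aldolate, but a tertiary zinc aldolate reverts readily and at 23 °C the mixture should drain into the trans-fused chelate, because perhydroazulen-4-ones with an angular methyl group are more stable trans-fused than cis-fused. The step needs site selectivity between the two β-carbons (C1 is flanked by the C10 methylene, C8 by the carbon bearing the silyloxy group), 1,4- over 1,2-addition (secured by copper), and survival of the γ-silyloxy dienone (secured by the weakly basic, aprotic zinc medium, which does not deprotonate C10).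

Step 10
Reactants: 17 (3R,3aR,7R,8aR)-7-[(tert-butyldimethylsilyl)oxy]-3-hydroxy-3-isopropyl-6,8a-dimethyl-2,3,3a,7,8,8a-hexahydroazulen-4(1H)-one
Product: 18 (3R,3aS,4S,7R,8aR)-7-[(tert-butyldimethylsilyl)oxy]-3-isopropyl-6,8a-dimethyl-1,2,3,3a,4,7,8,8a-octahydroazulene-3,4-diol
Conditions: Me4NBH(OAc)3, MeCN/AcOH, −20 °C; aq work-up
Reagents that add atoms: none
Why: Evans–Saksena reduction, in which the β-oriented C4 hydroxyl replaces an acetate on boron and delivers hydride intramolecularly to the β face of C6, giving the 1,3-anti diol with the 6α-hydroxyl, while the unbound reagent neither reduces the enone nor adds 1,4.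

Step 11
Reactants: 18 (3R,3aS,4S,7R,8aR)-7-[(tert-butyldimethylsilyl)oxy]-3-isopropyl-6,8a-dimethyl-1,2,3,3a,4,7,8,8a-octahydroazulene-3,4-diol; 19 4-methoxybenzoyl chloride
Product: 20 (3R,3aS,4S,7R,8aR)-7-[(tert-butyldimethylsilyl)oxy]-3-hydroxy-3-isopropyl-6,8a-dimethyl-1,2,3,3a,4,7,8,8a-octahydroazulen-4-yl 4-methoxybenzoate
Conditions: Et3N, DMAP (cat.), toluene, 60 °C
Reagents that add atoms: none
Why: DMAP-catalysed acylation with retention at C6, in which only the secondary allylic C6 hydroxyl reacts because the tertiary C4 hydroxyl is too hindered and C9 is silylated.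

Step 12
Reactants: 20 (3R,3aS,4S,7R,8aR)-7-[(tert-butyldimethylsilyl)oxy]-3-hydroxy-3-isopropyl-6,8a-dimethyl-1,2,3,3a,4,7,8,8a-octahydroazulen-4-yl 4-methoxybenzoate
Product: 21 (3R,3aS,4S,7R,8aR)-3,7-dihydroxy-3-isopropyl-6,8a-dimethyl-1,2,3,3a,4,7,8,8a-octahydroazulen-4-yl 4-methoxybenzoate (target)
Conditions: HF·pyridine, pyridine/THF, 0 to 23 °C
Reagents that add atoms: none
Why: Fluoride-driven cleavage of the Si–O bond under buffered conditions frees the C9 hydroxyl with retention and leaves the ester, the alkene and the tertiary alcohol untouched.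

Compound list
1 | methacrolein | C=C(C)C=O | starting material
2 | tributyl(2-methylallyl)stannane | C=C(C)C[Sn](CCCC)(CCCC)CCCC | starting material
3 | (R)-2,5-dimethylhexa-1,5-dien-3-ol | C=C(C)[C@H](O)CC(C)=C | intermediate
4 | acryloyl chloride | C=CC(=O)Cl | starting material
5 | (R)-2,5-dimethylhexa-1,5-dien-3-yl acrylate | C=C(C)[C@H](OC(=O)C=C)CC(C)=C | intermediate
6 | (R)-4-methyl-6-(prop-1-en-2-yl)-5,6-dihydro-2H-pyran-2-one | C=C(C)[C@H]1CC(C)=CC(=O)O1 | intermediate
7 | (R,Z)-5-hydroxy-N-methoxy-N,3,6-trimethylhepta-2,6-dienamide | C=C(C)[C@H](O)C/C(C)=C\C(=O)N(C)OC | intermediate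
8 | (R,Z)-5-[(tert-butyldimethylsilyl)oxy]-N-methoxy-N,3,6-trimethylhepta-2,6-dienamide | C=C(C)[C@H](O[Si](C)(C)C(C)(C)C)C/C(C)=C\C(=O)N(C)OC | intermediate
9 | vinylmagnesium bromide | C=C[Mg]Br | starting material
10 | (R,Z)-7-[(tert-butyldimethylsilyl)oxy]-5,8-dimethylnona-1,4,8-trien-3-one | C=C(C)[C@H](O[Si](C)(C)C(C)(C)C)C/C(C)=C\C(=O)C=C | intermediate
11 | (R)-4-[(tert-butyldimethylsilyl)oxy]-3,6-dimethylcyclohepta-2,6-dien-1-one | O=C1C=C(C)[C@H](O[Si](C)(C)C(C)(C)C)CC(C)=C1 | intermediate
12 | methyl isobutyrate | COC(=O)C(C)C | starting material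
13 | ethylmagnesium bromide | CC[Mg]Br | starting material
14 | 1-isopropylcyclopropan-1-ol | CC(C)C1(O)CC1 | intermediate
15 | bis(4-methyl-3-oxopentyl)zinc (zinc homoenolate) | CC(C)C(=O)CC[Zn]CCC(=O)C(C)C | intermediate
16 | (4-methyl-3-oxopentyl)zinc dienolate of (4R,6R)-4-[(tert-butyldimethylsilyl)oxy]-3,6-dimethyl-6-(4-methyl-3-oxopentyl)cyclohept-2-en-1-one | CC(C)C(=O)CC[Zn]OC1=C[C@](C)(CCC(=O)C(C)C)C[C@@H](O[Si](C)(C)C(C)(C)C)C(C)=C1 | intermediate
17 | (3R,3aR,7R,8aR)-7-[(tert-butyldimethylsilyl)oxy]-3-hydroxy-3-isopropyl-6,8a-dimethyl-2,3,3a,7,8,8a-hexahydroazulen-4(1H)-one (trans-fused; 4β-OH, 9β-OTBS, 1β-Me, 5α-H) | O=C1C=C(C)[C@H](O[Si](C)(C)C(C)(C)C)C[C@@]2(C)CC[C@@](O)(C(C)C)[C@H]12 | intermediate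
18 | (3R,3aS,4S,7R,8aR)-7-[(tert-butyldimethylsilyl)oxy]-3-isopropyl-6,8a-dimethyl-1,2,3,3a,4,7,8,8a-octahydroazulene-3,4-diol | O[C@H]1C=C(C)[C@H](O[Si](C)(C)C(C)(C)C)C[C@@]2(C)CC[C@@](O)(C(C)C)[C@H]12 | intermediate
19 | 4-methoxybenzoyl chloride | COc1ccc(C(=O)Cl)cc1 | starting material
20 | (3R,3aS,4S,7R,8aR)-7-[(tert-butyldimethylsilyl)oxy]-3-hydroxy-3-isopropyl-6,8a-dimethyl-1,2,3,3a,4,7,8,8a-octahydroazulen-4-yl 4-methoxybenzoate | COc1ccc(C(=O)O[C@H]2C=C(C)[C@H](O[Si](C)(C)C(C)(C)C)C[C@@]3(C)CC[C@@](O)(C(C)C)[C@H]23)cc1 | intermediate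
21 | (3R,3aS,4S,7R,8aR)-3,7-dihydroxy-3-isopropyl-6,8a-dimethyl-1,2,3,3a,4,7,8,8a-octahydroazulen-4-yl 4-methoxybenzoate | COc1ccc(C(=O)O[C@H]2C=C(C)[C@H](O)C[C@@]3(C)CC[C@@](O)(C(C)C)[C@H]23)cc1 | target

Total step count: 12. Longest linear sequence: 11 (steps 1–7 and 9–12).

Steps most likely to fail

Step 9.
- What may go wrong: sluggish transfer of the homoenolate to the hindered β-carbon; attack at the other β-carbon or a second addition; base-induced loss of silanol with aromatisation of ring B; arrest at the cis-fused aldolate; dehydration of the aldol.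
- Fallback (known chemistry, from 11 back to 17): the homoenolate is replaced by its ketal-masked Grignard equivalent and the two bonds are made in separate steps.
- 4-Methylpent-1-en-3-one is treated with HBr and ethane-1,2-diol to give 2-(2-bromoethyl)-2-isopropyl-1,3-dioxolane F1.
- The Grignard reagent of F1 is added to 11 with CuBr·SMe2 (cat.), Me3SiCl and HMPA in THF at −78 °C, conditions known to quaternise β,β-disubstituted enones. Mild acidic work-up gives the keto ketal (4R,6R)-4-[(tert-butyldimethylsilyl)oxy]-6-[2-(2-isopropyl-1,3-dioxolan-2-yl)ethyl]-3,6-dimethylcyclohept-2-en-1-one F2.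
- PPTS in wet acetone frees the diketone (4R,6R)-4-[(tert-butyldimethylsilyl)oxy]-3,6-dimethyl-6-(4-methyl-3-oxopentyl)cyclohept-2-en-1-one F3.
- A separate aldol cyclisation under equilibrating conditions (K2CO3, MeOH) leads to 17.

Step 3.
- What may go wrong: competing closure on the isopropenyl group to the five-membered lactone, or slow turnover on two deactivated alkenes.
- Fallback (from 1 back to 8): no metathesis, and the Z alkene comes from a syn-carbocupration.
- Keck-type asymmetric propargylation of 1 with allenyltributylstannane under the same (R)-BINOL/Ti(OiPr)4 catalyst gives (R)-2-methylhex-1-en-5-yn-3-ol F4.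
- TBSCl/imidazole gives (R)-tert-butyldimethyl[(2-methylhex-1-en-5-yn-3-yl)oxy]silane F5.
- n-BuLi and then methyl chloroformate give methyl (R)-5-[(tert-butyldimethylsilyl)oxy]-6-methylhept-6-en-2-ynoate F6.
- Me2CuLi at −78 °C followed by protonation adds methyl and hydrogen syn, giving methyl (R,Z)-5-[(tert-butyldimethylsilyl)oxy]-3,6-dimethylhepta-2,6-dienoate F7.
- MeONHMe·HCl/iPrMgCl converts F7 into 8.

Step 7.
- What may go wrong: slow initiation on an electron-poor and a hindered alkene; Z-to-E isomerisation of the enone; dimerisation; loss of silanol from the product on prolonged heating.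
- Fallback (from 10 back to 11): ring B is closed at the alcohol oxidation level.
- Luche reduction (NaBH4, CeCl3·7H2O, MeOH) of 10 gives (4Z,7R)-7-[(tert-butyldimethylsilyl)oxy]-5,8-dimethylnona-1,4,8-trien-3-ol F8. Its new carbinol centre is of no consequence.
- The more reactive allylic-alcohol alkene undergoes ring-closing metathesis at 40 °C to (4R)-4-[(tert-butyldimethylsilyl)oxy]-3,6-dimethylcyclohepta-2,6-dien-1-ol F9.
- MnO2 in CH2Cl2 oxidises the doubly allylic alcohol to 11.

Further compounds
F1 | step 9 | 2-(2-bromoethyl)-2-isopropyl-1,3-dioxolane | CC(C)C1(CCBr)OCCO1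
F2 | step 9 | (4R,6R)-4-[(tert-butyldimethylsilyl)oxy]-6-[2-(2-isopropyl-1,3-dioxolan-2-yl)ethyl]-3,6-dimethylcyclohept-2-en-1-one | O=C1C[C@](C)(CCC2(C(C)C)OCCO2)C[C@@H](O[Si](C)(C)C(C)(C)C)C(C)=C1
F3 | step 9 | (4R,6R)-4-[(tert-butyldimethylsilyl)oxy]-3,6-dimethyl-6-(4-methyl-3-oxopentyl)cyclohept-2-en-1-one | O=C1C[C@](C)(CCC(=O)C(C)C)C[C@@H](O[Si](C)(C)C(C)(C)C)C(C)=C1
F4 | step 3 | (R)-2-methylhex-1-en-5-yn-3-ol | C=C(C)[C@H](O)CC#C
F5 | step 3 | (R)-tert-butyldimethyl[(2-methylhex-1-en-5-yn-3-yl)oxy]silane | C=C(C)[C@H](O[Si](C)(C)C(C)(C)C)CC#C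
F6 | step 3 | methyl (R)-5-[(tert-butyldimethylsilyl)oxy]-6-methylhept-6-en-2-ynoate | C=C(C)[C@H](O[Si](C)(C)C(C)(C)C)CC#CC(=O)OC
F7 | step 3 | methyl (R,Z)-5-[(tert-butyldimethylsilyl)oxy]-3,6-dimethylhepta-2,6-dienoate | C=C(C)[C@H](O[Si](C)(C)C(C)(C)C)C/C(C)=C\C(=O)OC
F8 | step 7 | (4Z,7R)-7-[(tert-butyldimethylsilyl)oxy]-5,8-dimethylnona-1,4,8-trien-3-ol | C=C(C)[C@H](O[Si](C)(C)C(C)(C)C)C/C(C)=C\C(O)C=C
F9 | step 7 | (4R)-4-[(tert-butyldimethylsilyl)oxy]-3,6-dimethylcyclohepta-2,6-dien-1-ol | OC1C=C(C)[C@H](O[Si](C)(C)C(C)(C)C)CC(C)=C1
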